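The route rests on cutting ring C of the lower flavan-3,4-diol unit at O1–C2 and C4a–C4. In the key step the free phenol O1–H of ring A and its only unsubstituted ortho carbon (C4a, para to the 7-hydroxyl) in pentabenzyl phenol 18 are joined to (2S,3S)-cis-epoxy aldehyde 22. Titanium-templated ortho-hydroxyalkylation makes C4a–C4, then the tethered aryloxide opens the benzylic epoxide carbon with inversion to make O1–C2, so ring C and its all-cis C2/C3/C4 triad arise in one operation. The same annulation first builds the upper unit, whose C4 hydroxyl is then exchanged for the ring-A precursor by Friedel–Crafts arylation.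

Key step: step 14

Remark: titanium aryloxides and chelates (8, 9, 23, 24) are drawn as monomers for bookkeeping; their aggregation in solution is left open.

Step 1
Reactants: 1 3,4-bis(benzyloxy)benzaldehyde
Product: 2 ethyl (2Z)-3-[3,4-bis(benzyloxy)phenyl]prop-2-enoate
Conditions: ethyl 2-[bis(2-methylphenoxy)phosphoryl]acetate (1.1 equiv), NaH, THF, −78 °C → 0 °C
Reagents that add atoms: ethyl 2-[bis(2-methylphenoxy)phosphoryl]acetate, CCOC(=O)CP(=O)(Oc1ccccc1C)Oc1ccccc1C
Why: Ando variant of the Horner–Wadsworth–Emmons olefination, in which the electron-poor diaryl phosphonate makes elimination of the kinetically formed adduct fast, so the Z-enoate should predominate.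

Step 2
Reactants: 2 ethyl (2Z)-3-[3,4-bis(benzyloxy)phenyl]prop-2-enoate
Product: 3 ethyl (2S,3S)-3-[3,4-bis(benzyloxy)phenyl]oxirane-2-carboxylate (cis-glycidate)
Conditions: (S,S)-[N,N'-bis(3,5-di-tert-butylsalicylidene)-1,2-cyclohexanediaminato]MnCl (Jacobsen catalyst, trivalent manganese, 6 mol %), 4-phenylpyridine N-oxide (0.25 equiv), aq. NaOCl (pH 11.3), CH2Cl2, 0–4 °C
Reagents that add atoms: sodium hypochlorite, [Na+].[O-]Cl
Why: Jacobsen–Katsuki epoxidation of a conjugated cis-disubstituted alkene, where side-on approach to the oxo-manganese species under the (S,S)-ligand should give the (2S,3S)-cis-epoxide and the N-oxide additive limits collapse to the trans-epoxide.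

Step 3
Reactants: 3 ethyl (2S,3S)-3-[3,4-bis(benzyloxy)phenyl]oxirane-2-carboxylate
Product: 4 (2S,3S)-3-[3,4-bis(benzyloxy)phenyl]oxirane-2-carbaldehyde (cis)
Conditions: i-Bu2AlH (1.05 equiv), CH2Cl2, −78 °C; MeOH, then aq. potassium sodium tartrate; used at once
Reagents that add atoms: none
Why: Partial ester reduction, in which the α-oxygenated tetrahedral aluminium hemiacetal is stable at −78 °C and releases the aldehyde only on neutral work-up, which should leave the epimerisable cis-epoxy aldehyde intact.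

Step 4
Reactants: 5 2,3-bis(benzyloxy)benzaldehyde
Product: 7 2,3-bis(benzyloxy)phenol, via aryl formate 6 (not isolated)
Conditions: mCPBA, CH2Cl2, 0 °C → rt; aq. NaHCO3 wash; then Et3N (cat.), MeOH, rt
Reagents that add atoms: 3-chloroperoxybenzoic acid, OOC(=O)c1cccc(Cl)c1
Why: Baeyer–Villiger (Dakin-type) oxidation, in which the ortho-alkoxyaryl group migrates in the Criegee intermediate and the aryl formate is cleaved by base-catalysed methanolysis.

Step 5
Reactants: 7 2,3-bis(benzyloxy)phenol; 4 (2S,3S)-3-[3,4-bis(benzyloxy)phenyl]oxirane-2-carbaldehyde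
Product: 10 (2R,3R,4R)-7,8-bis(benzyloxy)-2-[3,4-bis(benzyloxy)phenyl]-3,4-dihydro-2H-chromene-3,4-diol, via titanium aryloxide 8 (not isolated), via titanium-bound epoxy carbinol 9 (not isolated)
Conditions: 7, Ti(OiPr)4 (1.2 equiv), toluene, rt, i-PrOH removed in vacuo; 4 (1.2 equiv), CH2Cl2, −20 °C → rt, then 40 °C; aq. potassium sodium tartrate
Reagents that add atoms: none
Why: Proposed new method: the titanium aryloxide of 7 should deliver aldehyde 4 to its only free ortho carbon (ortho-specific hydroxyalkylation of metal phenolates, Felkin–Anh addition anti to the epoxide C–O setting C4 as R), and the aryloxide oxygen should then open the titanium-chelated cis-epoxide at its benzylic carbon in a 6-endo closure with inversion (setting C2 as R, C3 coming from 4), the closest known reaction types being the titanium alkoxide-mediated phenol–enal chromene annulation and the Ti(OiPr)4-mediated C3-selective opening of 2,3-epoxy alcohols.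

Step 6
Reactants: 11 resorcinol
Product: 12 1,3-bis(methoxymethoxy)benzene
Conditions: MOMCl (2.4 equiv), i-Pr2NEt, CH2Cl2, 0 °C → rt
Reagents that add atoms: chloromethyl methyl ether, COCCl
Why: Williamson-type O-alkylation, giving the pair of acetal directing groups needed for the next step.

Step 7
Reactants: 12 1,3-bis(methoxymethoxy)benzene
Product: 15 2,6-bis(methoxymethoxy)phenol, via aryllithium 13 (not isolated), via dimethyl arylboronate 14 (not isolated)
Conditions: n-BuLi, THF, 0 °C → rt; B(OMe)3, −78 °C → rt; then AcOH, 30% aq. H2O2, 0 °C → rt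
Reagents that add atoms: hydrogen peroxide, OO
Why: Directed ortho-metalation at C2 between the two acetal groups, borylation, and boronate oxidation by 1,2-aryl shift from boron to oxygen.

Step 8
Reactants: 15 2,6-bis(methoxymethoxy)phenol
Product: 16 2-(benzyloxy)-1,3-bis(methoxymethoxy)benzene
Conditions: BnBr, K2CO3, DMF, 60 °C
Reagents that add atoms: benzyl bromide, BrCc1ccccc1
Why: Williamson ether synthesis on the hindered phenoxide in a dipolar aprotic solvent.

Step 9
Reactants: 16 2-(benzyloxy)-1,3-bis(methoxymethoxy)benzene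
Product: 17 2-(benzyloxy)benzene-1,3-diol
Conditions: HCl (cat.), MeOH, 45 °C
Reagents that add atoms: none
Why: Acid-catalysed acetal exchange should remove both MOM groups as dimethoxymethane while the benzyl ether stays.

Step 10
Reactants: 10 (2R,3R,4R)-7,8-bis(benzyloxy)-2-[3,4-bis(benzyloxy)phenyl]-3,4-dihydro-2H-chromene-3,4-diol; 17 2-(benzyloxy)benzene-1,3-diol
Product: 18 (2R,3R,4S)-7,8-bis(benzyloxy)-4-[3-(benzyloxy)-2,4-dihydroxyphenyl]-2-[3,4-bis(benzyloxy)phenyl]-3,4-dihydro-2H-chromen-3-ol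
Conditions: 17 (4 equiv), BF3·OEt2 (0.3 equiv), CH2Cl2–THF, −20 °C → 0 °C
Reagents that add atoms: none
Why: Friedel–Crafts (SN1) arylation, in which BF3 ionises the C4 hydroxyl to a cation stabilised by O1 and the para 7-benzyloxy group, the symmetric resorcinol 17 (in excess, to suppress oligomers) can react only at its equivalent 4/6 positions, and attack anti to the 3-hydroxyl of the 2,3-cis cation should set C4 as S (3,4-trans).

Step 11
Reactants: 19 4-(benzyloxy)benzaldehyde
Product: 20 ethyl (2Z)-3-[4-(benzyloxy)phenyl]prop-2-enoate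
Conditions: ethyl 2-[bis(2-methylphenoxy)phosphoryl]acetate (1.1 equiv), NaH, THF, −78 °C → 0 °C
Reagents that add atoms: ethyl 2-[bis(2-methylphenoxy)phosphoryl]acetate, CCOC(=O)CP(=O)(Oc1ccccc1C)Oc1ccccc1C
Why: Ando variant of the Horner–Wadsworth–Emmons olefination, Z-selective for the same reason as in step 1.

Step 12
Reactants: 20 ethyl (2Z)-3-[4-(benzyloxy)phenyl]prop-2-enoate
Product: 21 ethyl (2S,3S)-3-[4-(benzyloxy)phenyl]oxirane-2-carboxylate (cis-glycidate)
Conditions: (S,S)-[N,N'-bis(3,5-di-tert-butylsalicylidene)-1,2-cyclohexanediaminato]MnCl (Jacobsen catalyst, trivalent manganese, 6 mol %), 4-phenylpyridine N-oxide (0.25 equiv), aq. NaOCl (pH 11.3), CH2Cl2, 0–4 °C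
Reagents that add atoms: sodium hypochlorite, [Na+].[O-]Cl
Why: Jacobsen–Katsuki epoxidation, in which the (S,S)-ligand should again give the (2S,3S)-cis-epoxide by side-on approach of the cis-alkene.

Step 13
Reactants: 21 ethyl (2S,3S)-3-[4-(benzyloxy)phenyl]oxirane-2-carboxylate
Product: 22 (2S,3S)-3-[4-(benzyloxy)phenyl]oxirane-2-carbaldehyde (cis)
Conditions: i-Bu2AlH (1.05 equiv), CH2Cl2, −78 °C; MeOH, then aq. potassium sodium tartrate; used at once
Reagents that add atoms: none
Why: Partial ester reduction through the low-temperature-stable aluminium hemiacetal, as in step 3, with neutral work-up to keep the cis-configuration.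

Step 14
Reactants: 18 (2R,3R,4S)-7,8-bis(benzyloxy)-4-[3-(benzyloxy)-2,4-dihydroxyphenyl]-2-[3,4-bis(benzyloxy)phenyl]-3,4-dihydro-2H-chromen-3-ol; 22 (2S,3S)-3-[4-(benzyloxy)phenyl]oxirane-2-carbaldehyde
Product: 25 (2R,3R,4R)-8-(benzyloxy)-6-{(2R,3R,4S)-7,8-bis(benzyloxy)-2-[3,4-bis(benzyloxy)phenyl]-3-hydroxy-3,4-dihydro-2H-chromen-4-yl}-2-[4-(benzyloxy)phenyl]-3,4-dihydro-2H-chromene-3,4,7-triol, via titanium aryloxide 23 (not isolated), via titanium-bound epoxy carbinol 24 (not isolated)
Conditions: 18, Ti(OiPr)4 (3.3 equiv), toluene, rt, i-PrOH removed in vacuo; 22 (1.3 equiv), CH2Cl2, −20 °C → rt, then 40 °C; aq. potassium sodium tartrate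
Reagents that add atoms: none
Why: Proposed new method: the titanium aryloxide at O1 of 18 should bind the aldehyde of 22 and deliver it to the ortho carbon C4a (ortho-specific hydroxyalkylation of metal phenolates, as in the titanium alkoxide-mediated phenol–enal chromene annulation), giving titanium-bound epoxy carbinol 24, whose aryloxide oxygen then opens the titanium-chelated 2,3-epoxy alkoxide at the distal benzylic carbon; the closest known reaction types for this second event are the Ti(OiPr)4-mediated C3-selective opening of 2,3-epoxy alcohols and the phenoxide closure of aryl epoxides used for flavan-3-ols. Ring C closes in the 6-endo-tet mode, preferred over 5-exo because the attacked carbon is benzylic and activated by the para-benzyloxyphenyl group and because titanium held between the C4 alkoxide and the epoxide oxygen directs attack to the distal carbon. C4 (R) is set in the C–C bond formation by Felkin–Anh addition anti to the epoxide C–O bond, the weakly Lewis acidic triisopropoxytitanium aryloxide disfavouring the chelate (syn) mode; C3 (R) is carried in from 22; C2 (R) arises by inversion at the benzylic carbon of the cis-epoxide, which places 2-aryl and 3-OH cis. Only the anti adduct can hold its C4–O and epoxide oxygen gauche on titanium in the half-chair transition state, so the 2,3-cis-3,4-cis isomer should be the one that cyclises readily. The step needs C- over O-attack at a single ring position: templated ortho delivery secures C-attack, the other ortho and para sites of the resorcinol-type ring are substituted, the upper ring A carries no free phenol, and the para 7-O–Ti group raises the nucleophilicity of C4a.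

Step 15
Reactants: 25 hexabenzyl ether (product of step 14)
Product: 26 (2R,3R,4R)-6-[(2R,3R,4S)-2-(3,4-dihydroxyphenyl)-3,7,8-trihydroxy-3,4-dihydro-2H-chromen-4-yl]-2-(4-hydroxyphenyl)-3,4-dihydro-2H-chromene-3,4,7,8-tetrol
Conditions: H2 (1 atm), Pd(OH)2/C, THF–EtOAc, rt; filtration under argon
Reagents that add atoms: none
Why: Hydrogenolysis of the six aryl benzyl ethers, where under neutral, non-nucleophilic conditions the secondary benzylic C4 hydroxyl, the cyclic benzylic C2–O1 ethers and the C4–C6 bond are expected to survive, as benzylic alcohols do in debenzylations of phenolic arylethanolamines.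

Compound list
1 | 3,4-bis(benzyloxy)benzaldehyde | O=Cc1ccc(OCc2ccccc2)c(OCc2ccccc2)c1 | starting material
2 | ethyl (2Z)-3-[3,4-bis(benzyloxy)phenyl]prop-2-enoate | CCOC(=O)/C=C\c1ccc(OCc2ccccc2)c(OCc2ccccc2)c1 | intermediate
3 | ethyl (2S,3S)-3-[3,4-bis(benzyloxy)phenyl]oxirane-2-carboxylate | CCOC(=O)[C@H]1O[C@H]1c1ccc(OCc2ccccc2)c(OCc2ccccc2)c1 | intermediate
4 | (2S,3S)-3-[3,4-bis(benzyloxy)phenyl]oxirane-2-carbaldehyde | O=C[C@H]1O[C@H]1c1ccc(OCc2ccccc2)c(OCc2ccccc2)c1 | intermediate
5 | 2,3-bis(benzyloxy)benzaldehyde | O=Cc1cccc(OCc2ccccc2)c1OCc1ccccc1 | starting material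
6 | 2,3-bis(benzyloxy)phenyl formate | O=COc1cccc(OCc2ccccc2)c1OCc1ccccc1 | intermediate
7 | 2,3-bis(benzyloxy)phenol | Oc1cccc(OCc2ccccc2)c1OCc1ccccc1 | intermediate
8 | [2,3-bis(benzyloxy)phenoxy]tri(propan-2-yloxy)titanium (titanium aryloxide of 7) | CC(C)O[Ti](OC(C)C)(OC(C)C)Oc1cccc(OCc2ccccc2)c1OCc1ccccc1 | intermediate
9 | di(propan-2-yloxy)titanium chelate, through the phenolic and carbinol oxygens, of (R)-[3,4-bis(benzyloxy)-2-hydroxyphenyl]{(2R,3S)-3-[3,4-bis(benzyloxy)phenyl]oxiran-2-yl}methanol | CC(C)O[Ti]1(OC(C)C)Oc2c(OCc3ccccc3)c(OCc3ccccc3)ccc2[C@@H](O1)[C@H]1O[C@H]1c1ccc(OCc2ccccc2)c(OCc2ccccc2)c1 | intermediate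
10 | (2R,3R,4R)-7,8-bis(benzyloxy)-2-[3,4-bis(benzyloxy)phenyl]-3,4-dihydro-2H-chromene-3,4-diol (2,3-cis-3,4-cis) | C(c1ccccc1)Oc1ccc(cc1OCc1ccccc1)[C@H]2Oc3c(ccc(OCc4ccccc4)c3OCc3ccccc3)[C@@H](O)[C@H]2O | intermediate
11 | resorcinol | Oc1cccc(O)c1 | starting material
12 | 1,3-bis(methoxymethoxy)benzene | COCOc1cccc(OCOC)c1 | intermediate
13 | [2,6-bis(methoxymethoxy)phenyl]lithium | [Li]c1c(OCOC)cccc1OCOC | intermediate
14 | dimethyl [2,6-bis(methoxymethoxy)phenyl]boronate | COB(OC)c1c(OCOC)cccc1OCOC | intermediate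
15 | 2,6-bis(methoxymethoxy)phenol | Oc1c(OCOC)cccc1OCOC | intermediate
16 | 2-(benzyloxy)-1,3-bis(methoxymethoxy)benzene | COCOc1cccc(OCOC)c1OCc1ccccc1 | intermediate
17 | 2-(benzyloxy)benzene-1,3-diol | Oc1cccc(O)c1OCc1ccccc1 | intermediate
18 | (2R,3R,4S)-7,8-bis(benzyloxy)-4-[3-(benzyloxy)-2,4-dihydroxyphenyl]-2-[3,4-bis(benzyloxy)phenyl]-3,4-dihydro-2H-chromen-3-ol (2,3-cis-3,4-trans) | Oc1ccc(c(O)c1OCc1ccccc1)[C@H]2c3ccc(OCc4ccccc4)c(OCc4ccccc4)c3O[C@H](c3ccc(OCc4ccccc4)c(OCc4ccccc4)c3)[C@@H]2O | intermediate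
19 | 4-(benzyloxy)benzaldehyde | O=Cc1ccc(OCc2ccccc2)cc1 | starting material
20 | ethyl (2Z)-3-[4-(benzyloxy)phenyl]prop-2-enoate | CCOC(=O)/C=C\c1ccc(OCc2ccccc2)cc1 | intermediate
21 | ethyl (2S,3S)-3-[4-(benzyloxy)phenyl]oxirane-2-carboxylate | CCOC(=O)[C@H]1O[C@H]1c1ccc(OCc2ccccc2)cc1 | intermediate
22 | (2S,3S)-3-[4-(benzyloxy)phenyl]oxirane-2-carbaldehyde | O=C[C@H]1O[C@H]1c1ccc(OCc2ccccc2)cc1 | intermediate
23 | tris[tri(propan-2-yloxy)titanium] derivative of 18, titanated at both phenolic oxygens and at the 3-oxygen | CC(C)O[Ti](OC(C)C)(OC(C)C)Oc1ccc(c(O[Ti](OC(C)C)(OC(C)C)OC(C)C)c1OCc1ccccc1)[C@H]2c3ccc(OCc4ccccc4)c(OCc4ccccc4)c3O[C@H](c3ccc(OCc4ccccc4)c(OCc4ccccc4)c3)[C@@H]2O[Ti](OC(C)C)(OC(C)C)OC(C)C | intermediate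
24 | titanium-bound form (cyclic di(propan-2-yloxy)titanium chelate through the phenolic and carbinol oxygens; the other two hydroxyls as tri(propan-2-yloxy)titanium derivatives) of (R)-{3-(benzyloxy)-5-[(2R,3R,4S)-7,8-bis(benzyloxy)-2-[3,4-bis(benzyloxy)phenyl]-3-hydroxy-3,4-dihydro-2H-chromen-4-yl]-2,4-dihydroxyphenyl}{(2R,3S)-3-[4-(benzyloxy)phenyl]oxiran-2-yl}methanol | CC(C)O[Ti]1(OC(C)C)Oc2c(OCc3ccccc3)c(O[Ti](OC(C)C)(OC(C)C)OC(C)C)c([C@H]3c4ccc(OCc5ccccc5)c(OCc5ccccc5)c4O[C@H](c4ccc(OCc5ccccc5)c(OCc5ccccc5)c4)[C@@H]3O[Ti](OC(C)C)(OC(C)C)OC(C)C)cc2[C@@H](O1)[C@H]1O[C@H]1c1ccc(OCc2ccccc2)cc1 | intermediate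
25 | (2R,3R,4R)-8-(benzyloxy)-6-{(2R,3R,4S)-7,8-bis(benzyloxy)-2-[3,4-bis(benzyloxy)phenyl]-3-hydroxy-3,4-dihydro-2H-chromen-4-yl}-2-[4-(benzyloxy)phenyl]-3,4-dihydro-2H-chromene-3,4,7-triol | C(c1ccccc1)Oc1ccc([C@H]2Oc3c(cc([C@H]4c5ccc(OCc6ccccc6)c(OCc6ccccc6)c5O[C@H](c5ccc(OCc6ccccc6)c(OCc6ccccc6)c5)[C@@H]4O)c(O)c3OCc3ccccc3)[C@@H](O)[C@H]2O)cc1 | intermediate
26 | (2R,3R,4R)-6-[(2R,3R,4S)-2-(3,4-dihydroxyphenyl)-3,7,8-trihydroxy-3,4-dihydro-2H-chromen-4-yl]-2-(4-hydroxyphenyl)-3,4-dihydro-2H-chromene-3,4,7,8-tetrol | Oc1ccc([C@H]2Oc3c(cc([C@H]4c5ccc(O)c(O)c5O[C@H](c5ccc(O)c(O)c5)[C@@H]4O)c(O)c3O)[C@@H](O)[C@H]2O)cc1 | target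

Total step count: 15. Longest linear sequence: 7 steps (steps 1, 2, 3, 5, 10, 14, 15; the branch through steps 6–9 is equally long).

Steps most likely to fail

1. Step 14 (proposed new method). The electron-rich benzylic epoxide carbon may ionise on titanium before the aryloxide closes the ring. That would erode the inversion at C2 and allow isopropoxide transfer. The C–C bond formation may also be slow on the crowded, poly-titanated phenol, and C4 may lose its configuration through quinone methide formation from the 7-O-titanate.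

2. Step 5 (proposed new method). The same ionisation of the epoxide ahead of ring closure, or competing isopropoxide opening, may lower the 2,3-cis selectivity on the simple phenol.

3. Step 2. With the electron-rich aryl group the radical intermediate of the manganese-oxo transfer may rotate before ring closure, giving trans-epoxide and lower enantiomeric purity, and the arene may be chlorinated by hypochlorite. The fallback moves the asymmetric step to the allylic alcohol; it sets out from 2 and comes back at 4. i-Bu2AlH (2.2 equiv, −78 °C) reduces 2 to the Z-allylic alcohol F1. Sharpless asymmetric epoxidation (Ti(OiPr)4, D-(−)-diisopropyl tartrate, t-BuOOH, 4 Å molecular sieves, CH2Cl2, −20 °C) gives the cis-epoxy alcohol F2, and Dess–Martin periodinane with NaHCO3 oxidises it to 4.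

Further compounds
F1 | step 2 | (2Z)-3-[3,4-bis(benzyloxy)phenyl]prop-2-en-1-ol | OC/C=C\c1ccc(OCc2ccccc2)c(OCc2ccccc2)c1
F2 | step 2 | {(2R,3S)-3-[3,4-bis(benzyloxy)phenyl]oxiran-2-yl}methanol (cis) | OC[C@H]1O[C@H]1c1ccc(OCc2ccccc2)c(OCc2ccccc2)c1
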